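**Retrosynthetic overview**
1. The target is a (2S)-flavanone. Ring C is the only ring to be made and is opened at O1–C2, which leads back to an (R)-β-hydroxy ketone (Mitsunobu closure with inversion, step 12).
2. Feature: ring A carries the ring oxygen O1 on C8a and the acyl carbon C4 on the adjacent C4a, between the C5 oxygen and the C8 prenyl group. The bonds C8a–O1 and C4a–C4 are cut together, giving a C4a/C8a aryne and an (R)-β-silyloxy carboxylate (acyl C–O insertion, step 10).
3. Aryne precursor 12 comes from phloroglucinol: bis-MOM ether, N-isopropylcarbamate, two carbamate-directed ortho-metalations run in one flask (TMS, then prenyl), then exchange of carbamate for triflate.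
4. Acid 20 comes from 3'-bromo-4'-methoxyacetophenone: Negishi alkylation, Claisen condensation, asymmetric transfer hydrogenation (sets the only stereocentre), silylation, saponification.
5. Ring order: rings A and B are bought as benzene rings; ring C closes in step 12 and MOM removal follows.

Key step: step 10

**Route**

Step 1
Reactants: 1 phloroglucinol
Product: 2 3,5-bis(methoxymethoxy)phenol
Conditions: MOMCl (2.0 equiv), iPr2NEt (2.2 equiv), DMF, 0 °C → rt; chromatography, mono- and tris-ethers recycled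
Reagents that add atoms: chloromethyl methyl ether, COCCl
Why: O-alkylation (Williamson-type acetal formation) of the threefold symmetric triphenol with two equivalents of MOMCl should give the bis-ether as the main component of a statistical mixture, from which it is separated.

Step 2
Reactants: 2 3,5-bis(methoxymethoxy)phenol
Product: 3 3,5-bis(methoxymethoxy)phenyl N-isopropylcarbamate
Conditions: iPrNCO, Et3N (cat.), CH2Cl2, rt
Reagents that add atoms: isopropyl isocyanate, CC(C)N=C=O
Why: Amine-catalysed addition of the phenol to the isocyanate (carbamoylation) installs a strong ortho-directing group that can later be removed under mild basic conditions.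

Step 3
Reactants: 3 3,5-bis(methoxymethoxy)phenyl N-isopropylcarbamate; 4 prenyl bromide (1-bromo-3-methylbut-2-ene)
Product: 10 3,5-bis(methoxymethoxy)-2-(3-methylbut-2-en-1-yl)-6-(trimethylsilyl)phenyl N-isopropylcarbamate, via N-silyl carbamate 5 (not isolated), via 2-lithio N-silyl carbamate 6 (not isolated), via N,2-bis(trimethylsilyl) carbamate 7 (not isolated), via 6-lithio carbamate 8 (not isolated), via N-silyl prenylated carbamate 9 (not isolated)
Conditions: TMSOTf (1.05 equiv), TMEDA (2.2 equiv), Et2O, 0 °C → rt; n-BuLi (2.1 equiv), −78 °C; TMSCl (1.1 equiv), −78 °C, 1 h; n-BuLi (1.3 equiv), −78 °C; 4 (2.0 equiv), −78 → −20 °C; sat. aq NH4Cl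
Reagents that add atoms: chlorotrimethylsilane, C[Si](C)(C)Cl
Why: Two carbamate-directed ortho-metalations run consecutively in one flask: the N-silylated carbamate (TMSOTf buffered by TMEDA should leave the MOM ethers alone, and the first equivalent of n-BuLi is taken up by the TMEDA·HOTf salt) and the neighbouring OMOM group should guide n-BuLi to C2 (equivalent to C6) in preference to C4 between the two MOM ethers, TMSCl silylates that aryllithium, and because the N–Si bond of 7 is still in place a second charge of n-BuLi can metalate the one remaining carbamate-flanked position C6, whose aryllithium is alkylated by the primary allylic bromide in an SN2 reaction at low temperature (before carbamoyl migration can set in), the N–Si bond being hydrolysed only on the final work-up.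

Step 4
Reactants: 10 3,5-bis(methoxymethoxy)-2-(3-methylbut-2-en-1-yl)-6-(trimethylsilyl)phenyl N-isopropylcarbamate
Product: 12 3,5-bis(methoxymethoxy)-2-(3-methylbut-2-en-1-yl)-6-(trimethylsilyl)phenyl trifluoromethanesulfonate, via silylphenol 11 (not isolated)
Conditions: DBU (1.5 equiv), Et2NH (1.2 equiv), MeCN, 40 °C; then PhNTf2 (1.5 equiv), rt
Reagents that add atoms: N-phenylbis(trifluoromethanesulfonimide), O=S(=O)(N(c1ccccc1)S(=O)(=O)C(F)(F)F)C(F)(F)F
Why: E1cB cleavage of the N-monoalkyl carbamate (the isocyanate is trapped by diethylamine) frees the hindered phenoxide, which is triflated in the same pot by the mild sulfonyl-transfer reagent without acid that could protodesilylate the ring.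

Step 5
Reactants: 13 1-(3-bromo-4-methoxyphenyl)ethan-1-one; 14 4-bromo-2-methylbut-1-ene
Product: 16 1-[4-methoxy-3-(3-methylbut-3-en-1-yl)phenyl]ethan-1-one, via (3-methylbut-3-en-1-yl)zinc bromide 15 (not isolated)
Conditions: 14, Zn dust, I2 (5 mol %), DMA, 70 °C; then 13, Pd(OAc)2 (2 mol %), SPhos (4 mol %), THF, rt → 45 °C
Reagents that add atoms: none
Why: Negishi sp3–sp2 cross-coupling: the primary alkylzinc bromide tolerates the methyl ketone, and the bulky biarylphosphine favours reductive elimination over β-hydride loss, so the isopentenyl chain is attached ortho to the methoxy group in one step.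

Step 6
Reactants: 16 1-[4-methoxy-3-(3-methylbut-3-en-1-yl)phenyl]ethan-1-one
Product: 17 ethyl 3-[4-methoxy-3-(3-methylbut-3-en-1-yl)phenyl]-3-oxopropanoate
Conditions: NaH (2.5 equiv), (EtO)2CO, THF, reflux, slow addition of 16; AcOH, aq work-up
Reagents that add atoms: diethyl carbonate, CCOC(=O)OCC
Why: Crossed Claisen condensation of the ketone enolate with diethyl carbonate is driven to completion by deprotonation of the β-keto ester formed.

Step 7
Reactants: 17 ethyl 3-[4-methoxy-3-(3-methylbut-3-en-1-yl)phenyl]-3-oxopropanoate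
Product: 18 ethyl (3R)-3-hydroxy-3-[4-methoxy-3-(3-methylbut-3-en-1-yl)phenyl]propanoate
Conditions: RuCl[(R,R)-TsDPEN](p-cymene) (1 mol %), HCO2H/Et3N (5:2), DMF, 40 °C
Reagents that add atoms: none
Why: Noyori asymmetric transfer hydrogenation: as with acetophenone, the (R,R)-ligand should deliver hydride to the aryl ketone face that gives the (R)-benzylic carbinol (aryl group oriented by the CH/π contact with the arene ligand), and the isolated 1,1-disubstituted alkene is not reduced.

Step 8
Reactants: 18 ethyl (3R)-3-hydroxy-3-[4-methoxy-3-(3-methylbut-3-en-1-yl)phenyl]propanoate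
Product: 19 ethyl (3R)-3-(tert-butyldimethylsilyloxy)-3-[4-methoxy-3-(3-methylbut-3-en-1-yl)phenyl]propanoate
Conditions: TBSCl, imidazole, DMF, rt
Reagents that add atoms: tert-butyldimethylsilyl chloride, CC(C)(C)[Si](C)(C)Cl
Why: Imidazole-promoted O-silylation protects the secondary carbinol, so that it cannot add to the aryne later, without touching the stereocentre.

Step 9
Reactants: 19 ethyl (3R)-3-(tert-butyldimethylsilyloxy)-3-[4-methoxy-3-(3-methylbut-3-en-1-yl)phenyl]propanoate
Product: 20 (3R)-3-(tert-butyldimethylsilyloxy)-3-[4-methoxy-3-(3-methylbut-3-en-1-yl)phenyl]propanoic acid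
Conditions: LiOH·H2O, THF/MeOH/H2O, 0 °C → rt; 1 M HCl to pH 4, 0 °C
Reagents that add atoms: lithium hydroxide, [Li+].[OH-]
Why: Saponification of the ethyl ester at or below room temperature should leave the β-silyloxy group in place, since the carboxylate formed is not prone to E1cB elimination.

Step 10
Reactants: 20 (3R)-3-(tert-butyldimethylsilyloxy)-3-[4-methoxy-3-(3-methylbut-3-en-1-yl)phenyl]propanoic acid; 12 3,5-bis(methoxymethoxy)-2-(3-methylbut-2-en-1-yl)-6-(trimethylsilyl)phenyl trifluoromethanesulfonate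
Product: 24 (3R)-3-(tert-butyldimethylsilyloxy)-1-[2-hydroxy-4,6-bis(methoxymethoxy)-3-(3-methylbut-2-en-1-yl)phenyl]-3-[4-methoxy-3-(3-methylbut-3-en-1-yl)phenyl]propan-1-one, via cesium carboxylate 21 (not isolated), via aryne 22 (not isolated), via aryl cesium ester 23 (not isolated)
Conditions: 20, Cs2CO3 (0.5 equiv), MeOH, rt, evaporate, dry (PhMe azeotrope); 12 (1.2 equiv), CsF (3 equiv), 18-crown-6, THF, rt; AcOH (1.1 equiv), 0 °C
Reagents that add atoms: none
Why: Fluoride removes the trimethylsilyl group of 12 and triflate departs, giving aryne 22 between C4a and C8a; the carboxylate of 21 O-arylates it at C8a, and the aryl anion 23, with its charge on C4a, adds across to the neighbouring ester carbonyl, whereupon collapse of the strained four-membered alkoxide moves the acyl group from oxygen to carbon and leaves the 2-acylphenoxide, so that C8a–O1 and C4a–C4 are made in one operation. The closest known reaction is the insertion of fluoride-generated arynes into the C–O bond of carboxylic acids, an O-arylation followed by an anionic Fries-type 1,3 acyl shift. No ring is closed and no stereocentre is formed; the carbinol centre takes no part and should be carried through unchanged. Regioselectivity is needed and is secured by the OMOM group on the carbon next to the aryne (the future C5), which polarises and distorts the triple bond so that the nucleophile enters at the remote terminus C8a beside the prenyl group and the charge develops at C4a ortho to oxygen; this effect should outweigh the smaller opposing steric effect of the prenyl group. The acid is used as its dry cesium salt in THF so that no proton donor intercepts the aryl anion as the simple aryl ester, and the crown ether lets CsF act at ambient temperature, where the β-silyloxy ketone should escape β-elimination and desilylation.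

Step 11
Reactants: 24 (3R)-3-(tert-butyldimethylsilyloxy)-1-[2-hydroxy-4,6-bis(methoxymethoxy)-3-(3-methylbut-2-en-1-yl)phenyl]-3-[4-methoxy-3-(3-methylbut-3-en-1-yl)phenyl]propan-1-one
Product: 25 (3R)-3-hydroxy-1-[2-hydroxy-4,6-bis(methoxymethoxy)-3-(3-methylbut-2-en-1-yl)phenyl]-3-[4-methoxy-3-(3-methylbut-3-en-1-yl)phenyl]propan-1-one
Conditions: HF·pyridine, pyridine, THF, 0 °C → rt
Reagents that add atoms: none
Why: Buffered, weakly acidic fluoride desilylation avoids the basic conditions under which a β-silyloxy ketone eliminates, and should leave the MOM ethers and both alkenes untouched.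

Step 12
Reactants: 25 (3R)-3-hydroxy-1-[2-hydroxy-4,6-bis(methoxymethoxy)-3-(3-methylbut-2-en-1-yl)phenyl]-3-[4-methoxy-3-(3-methylbut-3-en-1-yl)phenyl]propan-1-one
Product: 26 (2S)-5,7-bis(methoxymethoxy)-2-[4-methoxy-3-(3-methylbut-3-en-1-yl)phenyl]-8-(3-methylbut-2-en-1-yl)chroman-4-one
Conditions: PPh3, DIAD (slow addition), PhMe, 0 °C
Reagents that add atoms: none
Why: Intramolecular Mitsunobu etherification: the only free phenol displaces the activated secondary carbinol in a 6-exo-tet SN2 closure of ring C, so the (R)-carbinol is inverted to the (2S)-flavanone centre, the low temperature and non-polar solvent being chosen to disfavour ionisation at the benzylic carbon.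

Step 13
Reactants: 26 (2S)-5,7-bis(methoxymethoxy)-2-[4-methoxy-3-(3-methylbut-3-en-1-yl)phenyl]-8-(3-methylbut-2-en-1-yl)chroman-4-one
Product: 28 (2S)-5,7-dihydroxy-2-[4-methoxy-3-(3-methylbut-3-en-1-yl)phenyl]-8-(3-methylbut-2-en-1-yl)chroman-4-one (CNP0286775.1), via bis(trimethylsilyl) ether 27 (not isolated)
Conditions: TMSOTf (4 equiv), 2,2'-bipyridyl (6 equiv), MeCN, 0 °C → rt; then H2O
Reagents that add atoms: none
Why: Silyl triflate–bipyridyl cleavage of aromatic MOM ethers: silicon is transferred to the aryl oxygens while bipyridyl captures the methoxymethyl unit, and water then hydrolyses the labile aryl silyl ethers, so no free Brønsted acid meets the prenyl group beside the C7 hydroxyl, the isopentenyl alkene or the C2 stereocentre.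

**Compound list**
1 | phloroglucinol | Oc1cc(O)cc(O)c1 | starting material
2 | 3,5-bis(methoxymethoxy)phenol | Oc1cc(OCOC)cc(OCOC)c1 | intermediate
3 | 3,5-bis(methoxymethoxy)phenyl N-isopropylcarbamate | CC(C)NC(=O)Oc1cc(OCOC)cc(OCOC)c1 | intermediate
4 | prenyl bromide (1-bromo-3-methylbut-2-ene) | CC(C)=CCBr | starting material
5 | 3,5-bis(methoxymethoxy)phenyl N-isopropyl-N-(trimethylsilyl)carbamate | CC(C)N([Si](C)(C)C)C(=O)Oc1cc(OCOC)cc(OCOC)c1 | intermediate
6 | 2-lithio-3,5-bis(methoxymethoxy)phenyl N-isopropyl-N-(trimethylsilyl)carbamate | CC(C)N([Si](C)(C)C)C(=O)Oc1cc(OCOC)cc(OCOC)c1[Li] | intermediate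
7 | 3,5-bis(methoxymethoxy)-2-(trimethylsilyl)phenyl N-isopropyl-N-(trimethylsilyl)carbamate | CC(C)N([Si](C)(C)C)C(=O)Oc1cc(OCOC)cc(OCOC)c1[Si](C)(C)C | intermediate
8 | 2-lithio-3,5-bis(methoxymethoxy)-6-(trimethylsilyl)phenyl N-isopropyl-N-(trimethylsilyl)carbamate | CC(C)N([Si](C)(C)C)C(=O)Oc1c([Li])c(OCOC)cc(OCOC)c1[Si](C)(C)C | intermediate
9 | 3,5-bis(methoxymethoxy)-2-(3-methylbut-2-en-1-yl)-6-(trimethylsilyl)phenyl N-isopropyl-N-(trimethylsilyl)carbamate | CC(C)N([Si](C)(C)C)C(=O)Oc1c(CC=C(C)C)c(OCOC)cc(OCOC)c1[Si](C)(C)C | intermediate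
10 | 3,5-bis(methoxymethoxy)-2-(3-methylbut-2-en-1-yl)-6-(trimethylsilyl)phenyl N-isopropylcarbamate | CC(C)NC(=O)Oc1c(CC=C(C)C)c(OCOC)cc(OCOC)c1[Si](C)(C)C | intermediate
11 | 3,5-bis(methoxymethoxy)-2-(3-methylbut-2-en-1-yl)-6-(trimethylsilyl)phenol | Oc1c(CC=C(C)C)c(OCOC)cc(OCOC)c1[Si](C)(C)C | intermediate
12 | 3,5-bis(methoxymethoxy)-2-(3-methylbut-2-en-1-yl)-6-(trimethylsilyl)phenyl trifluoromethanesulfonate | C[Si](C)(C)c1c(OCOC)cc(OCOC)c(CC=C(C)C)c1OS(=O)(=O)C(F)(F)F | intermediate
13 | 1-(3-bromo-4-methoxyphenyl)ethan-1-one | CC(=O)c1ccc(OC)c(Br)c1 | starting material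
14 | 4-bromo-2-methylbut-1-ene | C=C(C)CCBr | starting material
15 | (3-methylbut-3-en-1-yl)zinc bromide | C=C(C)CC[Zn]Br | intermediate
16 | 1-[4-methoxy-3-(3-methylbut-3-en-1-yl)phenyl]ethan-1-one | CC(=O)c1ccc(OC)c(CCC(C)=C)c1 | intermediate
17 | ethyl 3-[4-methoxy-3-(3-methylbut-3-en-1-yl)phenyl]-3-oxopropanoate | CCOC(=O)CC(=O)c1ccc(OC)c(CCC(C)=C)c1 | intermediate
18 | ethyl (3R)-3-hydroxy-3-[4-methoxy-3-(3-methylbut-3-en-1-yl)phenyl]propanoate | CCOC(=O)C[C@H](c1ccc(OC)c(CCC(C)=C)c1)O | intermediate
19 | ethyl (3R)-3-(tert-butyldimethylsilyloxy)-3-[4-methoxy-3-(3-methylbut-3-en-1-yl)phenyl]propanoate | CCOC(=O)C[C@H](c1ccc(OC)c(CCC(C)=C)c1)O[Si](C)(C)C(C)(C)C | intermediate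
20 | (3R)-3-(tert-butyldimethylsilyloxy)-3-[4-methoxy-3-(3-methylbut-3-en-1-yl)phenyl]propanoic acid | OC(=O)C[C@H](c1ccc(OC)c(CCC(C)=C)c1)O[Si](C)(C)C(C)(C)C | intermediate
21 | cesium (3R)-3-(tert-butyldimethylsilyloxy)-3-[4-methoxy-3-(3-methylbut-3-en-1-yl)phenyl]propanoate | [Cs+].[O-]C(=O)C[C@H](c1ccc(OC)c(CCC(C)=C)c1)O[Si](C)(C)C(C)(C)C | intermediate
22 | 3,5-bis(methoxymethoxy)-6-(3-methylbut-2-en-1-yl)benzyne (aryne between C4a and C8a) | COCOC1=CC(OCOC)=C(CC=C(C)C)C#C1 | intermediate
23 | 2-cesio-3,5-bis(methoxymethoxy)-6-(3-methylbut-2-en-1-yl)phenyl (3R)-3-(tert-butyldimethylsilyloxy)-3-[4-methoxy-3-(3-methylbut-3-en-1-yl)phenyl]propanoate | [Cs]c1c(OCOC)cc(OCOC)c(CC=C(C)C)c1OC(=O)C[C@H](c1ccc(OC)c(CCC(C)=C)c1)O[Si](C)(C)C(C)(C)C | intermediate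
24 | (3R)-3-(tert-butyldimethylsilyloxy)-1-[2-hydroxy-4,6-bis(methoxymethoxy)-3-(3-methylbut-2-en-1-yl)phenyl]-3-[4-methoxy-3-(3-methylbut-3-en-1-yl)phenyl]propan-1-one | O=C(C[C@H](c1ccc(OC)c(CCC(C)=C)c1)O[Si](C)(C)C(C)(C)C)c1c(OCOC)cc(OCOC)c(CC=C(C)C)c1O | intermediate
25 | (3R)-3-hydroxy-1-[2-hydroxy-4,6-bis(methoxymethoxy)-3-(3-methylbut-2-en-1-yl)phenyl]-3-[4-methoxy-3-(3-methylbut-3-en-1-yl)phenyl]propan-1-one | O=C(C[C@H](c1ccc(OC)c(CCC(C)=C)c1)O)c1c(OCOC)cc(OCOC)c(CC=C(C)C)c1O | intermediate
26 | (2S)-5,7-bis(methoxymethoxy)-2-[4-methoxy-3-(3-methylbut-3-en-1-yl)phenyl]-8-(3-methylbut-2-en-1-yl)chroman-4-one | C=C(C)CCc1cc([C@@H]2CC(=O)c3c(OCOC)cc(OCOC)c(CC=C(C)C)c3O2)ccc1OC | intermediate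
27 | (2S)-2-[4-methoxy-3-(3-methylbut-3-en-1-yl)phenyl]-8-(3-methylbut-2-en-1-yl)-5,7-bis(trimethylsilyloxy)chroman-4-one | C=C(C)CCc1cc([C@@H]2CC(=O)c3c(O[Si](C)(C)C)cc(O[Si](C)(C)C)c(CC=C(C)C)c3O2)ccc1OC | intermediate
28 | (2S)-5,7-dihydroxy-2-[4-methoxy-3-(3-methylbut-3-en-1-yl)phenyl]-8-(3-methylbut-2-en-1-yl)chroman-4-one (CNP0286775.1) | C=C(C)CCc1cc([C@@H]2CC(=O)c3c(O)cc(O)c(CC=C(C)C)c3O2)ccc1OC | target

**Step count**
Total: 13 steps. Longest linear sequence: 9 steps (steps 5–9, then steps 10–13).

**Steps most likely to fail**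

Step 10. Three processes could spoil it:
- attack of the carboxylate at the wrong aryne terminus, which would lead to the regioisomeric ketone;
- protonation of the aryl anion before acyl transfer, by adventitious water or by the α-hydrogens of its own ester, which would stop at the aryl ester;
- fluoride- or phenoxide-induced β-elimination of silanolate from the product.

The fallback sets out from 3 and 20 and comes back at 24. Carbamate 3 is N-silylated and ortho-lithiated as in the first half of step 3 and alkylated with 4 in place of TMSCl to give 3,5-bis(methoxymethoxy)-2-(3-methylbut-2-en-1-yl)phenyl N-isopropylcarbamate F1. Acid 20 is converted with EDC·HCl, MeNHOMe·HCl and iPr2NEt in CH2Cl2 into the Weinreb amide (3R)-3-(tert-butyldimethylsilyloxy)-N-methoxy-3-[4-methoxy-3-(3-methylbut-3-en-1-yl)phenyl]-N-methylpropanamide F2. F1, N-silylated in situ, is ring-lithiated at C6 (s-BuLi, TMEDA, Et2O, −78 °C) and acylated with F2 to give 2-[(3R)-3-(tert-butyldimethylsilyloxy)-3-[4-methoxy-3-(3-methylbut-3-en-1-yl)phenyl]propanoyl]-3,5-bis(methoxymethoxy)-6-(3-methylbut-2-en-1-yl)phenyl N-isopropylcarbamate F3. E1cB cleavage of the carbamate (Et2NH, DBU, MeCN, rt) should then free the phenol 24. The carbamate oxygen keeps the three ring A oxygens differentiated, so the regiochemistry is fixed by directed metalation and not by the aryne.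

Step 12. The activated carbinol sits on an electron-rich, para-methoxy-substituted benzylic carbon. Ionisation there, or elimination to the chalcone followed by unselective oxa-Michael closure, would erode the enantiomeric purity. The fallback sets out from 25 and comes back at 26. Base-induced dehydration (KOH, EtOH, rt) should give (E)-1-[2-hydroxy-4,6-bis(methoxymethoxy)-3-(3-methylbut-2-en-1-yl)phenyl]-3-[4-methoxy-3-(3-methylbut-3-en-1-yl)phenyl]prop-2-en-1-one F4. Chalcone–flavanone isomerisation (NaOAc, EtOH, reflux) gives racemic 5,7-bis(methoxymethoxy)-2-[4-methoxy-3-(3-methylbut-3-en-1-yl)phenyl]-8-(3-methylbut-2-en-1-yl)chroman-4-one F5. Resolution by preparative chromatography on an amylose tris(3,5-dimethylphenylcarbamate) phase then gives the (2S)-enantiomer 26. The stereocentre is then set by resolution and no longer by stereospecific substitution.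

Step 3. Several processes could spoil the one-flask double metalation. Residual TMSCl or unquenched aryllithium from the first half could carry into the second. The second metalation could occur at C4 between the two MOM ethers instead of at C6. The carbamoyl group could migrate to the lithiated carbon on warming, or SN2′ attack on prenyl bromide could give the reverse-prenyl isomer. The fallback sets out from 3 and comes back at 11, which is then triflated with PhNTf2 as in the second half of step 4. The sequence of step 3 is stopped after the TMSCl quench and worked up with sat. aq NH4Cl, which hydrolyses the N–Si bond of 7 and gives 3,5-bis(methoxymethoxy)-2-(trimethylsilyl)phenyl N-isopropylcarbamate F6. Carbamate cleavage (Et2NH, DBU, MeCN, 40 °C) gives 3,5-bis(methoxymethoxy)-2-(trimethylsilyl)phenol F7. Copper-catalysed O-alkylation with 3-chloro-3-methylbut-1-yne (CuCl2 cat., DBU, MeCN, 0 °C) gives [2,4-bis(methoxymethoxy)-6-(2-methylbut-3-yn-2-yloxy)phenyl]trimethylsilane F8. Semihydrogenation (H2, Pd/CaCO3/Pb(OAc)2, quinoline, EtOAc) gives [2,4-bis(methoxymethoxy)-6-(2-methylbut-3-en-2-yloxy)phenyl]trimethylsilane F9. An aromatic Claisen rearrangement (PhMe, 110 °C) then delivers the prenyl group to the only free ortho carbon and gives 11. The prenyl group is thereby placed by a sigmatropic shift from the phenol oxygen, without a second lithiation.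

**Further compounds**
F1 | step 10 | 3,5-bis(methoxymethoxy)-2-(3-methylbut-2-en-1-yl)phenyl N-isopropylcarbamate | CC(C)NC(=O)Oc1c(CC=C(C)C)c(OCOC)cc(OCOC)c1
F2 | step 10 | (3R)-3-(tert-butyldimethylsilyloxy)-N-methoxy-3-[4-methoxy-3-(3-methylbut-3-en-1-yl)phenyl]-N-methylpropanamide | CON(C)C(=O)C[C@H](c1ccc(OC)c(CCC(C)=C)c1)O[Si](C)(C)C(C)(C)C
F3 | step 10 | 2-[(3R)-3-(tert-butyldimethylsilyloxy)-3-[4-methoxy-3-(3-methylbut-3-en-1-yl)phenyl]propanoyl]-3,5-bis(methoxymethoxy)-6-(3-methylbut-2-en-1-yl)phenyl N-isopropylcarbamate | CC(C)NC(=O)Oc1c(CC=C(C)C)c(OCOC)cc(OCOC)c1C(=O)C[C@H](c1ccc(OC)c(CCC(C)=C)c1)O[Si](C)(C)C(C)(C)C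
F4 | step 12 | (E)-1-[2-hydroxy-4,6-bis(methoxymethoxy)-3-(3-methylbut-2-en-1-yl)phenyl]-3-[4-methoxy-3-(3-methylbut-3-en-1-yl)phenyl]prop-2-en-1-one | O=C(/C=C/c1ccc(OC)c(CCC(C)=C)c1)c1c(OCOC)cc(OCOC)c(CC=C(C)C)c1O
F5 | step 12 | racemic 5,7-bis(methoxymethoxy)-2-[4-methoxy-3-(3-methylbut-3-en-1-yl)phenyl]-8-(3-methylbut-2-en-1-yl)chroman-4-one | C=C(C)CCc1cc(C2CC(=O)c3c(OCOC)cc(OCOC)c(CC=C(C)C)c3O2)ccc1OC
F6 | step 3 | 3,5-bis(methoxymethoxy)-2-(trimethylsilyl)phenyl N-isopropylcarbamate | CC(C)NC(=O)Oc1cc(OCOC)cc(OCOC)c1[Si](C)(C)C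
F7 | step 3 | 3,5-bis(methoxymethoxy)-2-(trimethylsilyl)phenol | Oc1cc(OCOC)cc(OCOC)c1[Si](C)(C)C
F8 | step 3 | [2,4-bis(methoxymethoxy)-6-(2-methylbut-3-yn-2-yloxy)phenyl]trimethylsilane | C#CC(C)(C)Oc1cc(OCOC)cc(OCOC)c1[Si](C)(C)C
F9 | step 3 | [2,4-bis(methoxymethoxy)-6-(2-methylbut-3-en-2-yloxy)phenyl]trimethylsilane | C=CC(C)(C)Oc1cc(OCOC)cc(OCOC)c1[Si](C)(C)C
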